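## Structural features

The target is a C25 terpenoid acid. A trans-fused decalin (ring A: C1–C5 and C10; ring B: C5–C10) carries at C9 a chain C11–C19, in which an E-trisubstituted C13=C14 alkene leads to a 4-methylbutenolide bound through its γ-carbon C16. Six stereocentres (C4, C5, C6, C8, C9, C10) form one contiguous array around ring B. C4 (CH3, CO2H) and C10 (CH3) are quaternary and flank C5–H; C8 is a tertiary carbinol whose axial methyl is 1,3-diaxial to the C10 methyl; C6 bears an equatorial hydroxyl peri to the equatorial carboxyl. The seventh centre, C16, is too remote for induction from the core and has to be brought in separately. Fragile points are the butenolide (acidic γ-hydrogen at C16, so base threatens epimerisation; hydroxide opens the lactone), the tertiary 8-hydroxyl (acid-promoted dehydration) and the 6-hydroxy acid pair (lactonisation); esters of the neopentyl carboxyl resist hydrolysis. The real difficulty is the bicycle: two quaternary carbons in a 1,3-relationship, four more centres and a trans fusion, all in one absolute sense. Ring A is bare apart from C4 and C10, and the key step uses exactly this: C10–C1–C2–C3–C4–C5 is the imprint of a [4+2] adduct of a C10-methyl diene (C10=C1–C2=C3) and an (E)-2-methyl enoate (C4=C5), linked by the oxygenated C6–C9 chain that becomes ring B.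

## Logic of the disconnections

33 from 32: the O–Si bond at O6 and the alkyl–oxygen bond of the C4 ester are cut. Both fall to fluoride, which acts at silicon and so is indifferent to the shielding of the neopentyl carboxyl. The gain is a one-step end game; the demand is a fluoride source mild enough for the butenolide.

32 from 22 and 30: the C12–C13 bond (sp3–sp2) is cut. The alkene geometry and C16 are then made in a small separate piece, and the core only has to offer a terminal alkene. The forward step must hydroborate that alkene selectively and couple under weakly basic conditions.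

30 from 28, 26, 24 and 23: the C13–I and C14–H bonds, the lactone (C17=C18 and O–C19), the C17–CH3 bond and the C14–C15 bond are cut in turn. This traces C16 to a commercial chiral epoxide. The demands are regiocontrol in the hydrometalation of a methyl alkyne and neutral conditions once the butenolide exists.

22 from 21, 20 and 19: C11=C12 is cut to a C11 aldehyde, the aldehyde is returned to the primary alcohol, and C1=C2 plus the cyclic acetal are restored. No stereocentre changes; the forward steps must leave the β-hydroxy aldehyde intact.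

19 from 18: the C5–C10 and C3–C4 bonds are cut, opening rings A and B at once and removing C4, C5 and C10 as stereocentres. What remains is an acyclic chain with three centres (C6, C8, C9). The forward cycloaddition must be endo and must use one diene face.

18 from 17, 16, 15, 9 and 13: the C2–C1 bond (vinyl group), the O–Si bond, the O–N bond, the C4=C5 bond and the C6–O bond are cut. The diene is made last because it would not survive the oxidants used earlier; C6 is set under catalyst control, independent of C8 and C9.

13 from 11 and 10: the P=C and ester C–O bonds are cut, leading back to a commercial silyl alcohol.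

9 from 7, 6 and 4: the C5 aldehyde is traced to the prenyl alkene, the acetal C–O bond to a benzyl-type ether, and the C10–CH3 and C1–I bonds to a terminal alkyne. The carbometalation is thus placed before any ester or acetal is present.

4 from 3, 2 and 1: the C9–C10 bond is cut to an acetylide and an epoxide, then the ether and the epoxide C–O bonds. C8 and C9 come from one asymmetric epoxidation; the ring opening must go at the secondary carbon with inversion.

## Other disconnections considered

Alternative 1: The cut lies in the side chain, at C14–C15 together with C13–CH3. In the forward direction alkyne A1 (complete bicyclic core, C4 carboxyl and O6 tied as a γ-lactone, 8-O-triethylsilyl) would be methylaluminated with Me3Al/Cp2ZrCl2, converted to the alanate with n-BuLi and added to the CH2 terminus of epoxide A2 to give A3. In its favour: syn carbometalation fixes the E geometry, C16 is imported from a small epoxide, and the butenolide is closed only after the C–C bond is made. On the side chain this is better than the chosen plan: it needs no separately built iodoalkene such as 30 and exposes no base-sensitive γ-centre to a coupling. Against it as the central idea: it closes no ring and creates no stereocentre, so A1 with six contiguous centres remains the unsolved problem. Me3Al also has to spare the lactone, and alanate openings of oxygenated epoxides tend to be slow. In comparison, the two plans address different parts of the structure (flexible chain versus congested core) and differ in mechanism (ionic σ-bond formation versus cycloaddition). The step counts of the end games would be similar once ketal removal and butenolide formation after the coupling are counted.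

Alternative 2: The cut is the C10–CH3 bond, disguised as the CH2 of a cyclopropane across C5–C10. Et2Zn/CH2I2 would cyclopropanate the tetrasubstituted alkene A4 syn to its 6β-hydroxyl to give A5. Later the alcohol would be oxidised, the C5–CH2 bond opened reductively next to the ketone, and the ketone reduced to the equatorial 6α-alcohol. In its favour: hydroxyl-directed Simmons–Smith delivery is highly predictable, so the configuration at C10 would rest on one reliable element, and no quaternary centre has to be forged in a cycloaddition with a hindered diene. On certainty at C10 it is the better plan. Against it: the decalin, the C4 quaternary centre and C9 must already exist in A4. The C6 hydroxyl must first be β and then be inverted through the ketone. Carbenoid addition to a tetrasubstituted alkene may be sluggish. In comparison, it builds a three-membered ring that is opened again and fixes essentially one centre, where the chosen step closes both carbocycles and sets three; it would also need more redox adjustments.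

Alternative 3: The cuts are C4–C5 and C1–C10, with the C4 carboxyl esterified to O6 as the tether. Heating dienoate ester A6 would close ring A and the γ-lactone to give A7. In its favour: the tether atoms are the carboxyl carbon and O6 of the target, so nothing is excised and both groups stay masked without protecting groups; this is better protecting-group economy than the chosen plan. It would also set C4, C5 and C10 relative to C6 in one step, equal to the chosen plan in stereocentres created. Against it: the ester must adopt its disfavoured s-cis conformation, the diene is electron-poor, the dienophile is an unactivated trisubstituted alkene, and both new bonds end at quaternary carbons, so forcing temperatures are to be expected. Ring B and the C8 and C9 centres would still have to be built from the sulfone on a crowded framework, and the lactone would have to be opened at the end beside the butenolide. In comparison, the chosen plan closes two carbocycles with C8 and C9 already in place, at the price of two extra protecting groups.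

Key step: step 13

Remarks on the chemistry (assumptions and corrections):
- Labdane numbering is used for the bicycle (C1–C10) and continued along the chain (C11–C19); α/β refer to the drawing with the C10 methyl β.
- Counted from the ester carbon, the cyclisation substrate is an undeca-2,8,10-trienoate (a deca-1,7,9-triene core, four-atom tether). A deca-2,7,9-trienoate would close a five-membered ring, so the precedent class is named accordingly.
- The cyclisation substrate 18 keeps the required skeleton but uses a 4-methoxybenzylidene acetal in place of an isopropylidene acetal. An isopropylidene acetal of this tertiary/primary 1,3-diol must place a methyl group syn-axial to the C8 substituent; the arylidene acetal has only H axial, forms in one step from the ether used in step 2, and leaves in the hydrogenation of step 14.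
- 18 carries a 2-(trimethylsilyl)ethyl ester in place of a methyl ester, because a neopentyl methyl ester could not be hydrolysed beside the butenolide.
- The alkyne is introduced by SN2 acetylide opening of the O-protected epoxide, because aluminium acetylides tend to open 3,3-disubstituted glycidols at the tertiary carbon. The carboalumination is done before any ester or acetal is present.
- The acetal carbon is assumed to have the thermodynamic configuration (aryl equatorial, 2S); it is lost in step 14.

## Steps

Step 1
Reactants: 1 geraniol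
Product: 2 (2R,3R)-2,3-epoxygeraniol
Conditions: Ti(OiPr)4 (5 mol%), D-(−)-diethyl tartrate (7 mol%), t-BuOOH, 4 Å MS, CH2Cl2, −20 °C
Reagents that add atoms: tert-butyl hydroperoxide, CC(C)(C)OO
Why: Sharpless asymmetric epoxidation of an E-trisubstituted allylic alcohol; the D-tartrate–titanium complex delivers oxygen to the face that gives the 2R,3R epoxide, which fixes C8 and prepares C9 for inversion.

Step 2
Reactants: 2 (2R,3R)-2,3-epoxygeraniol
Product: 3 (2R,3R)-epoxygeranyl 4-methoxybenzyl ether
Conditions: NaH, 4-MeOC6H4CH2Cl, Bu4NI (cat.), THF, 0 °C → rt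
Reagents that add atoms: 4-methoxybenzyl chloride, COc1ccc(CCl)cc1
Why: Williamson etherification; O-alkylation of the primary alkoxide in an aprotic medium should outrun Payne rearrangement, and the ether blocks that rearrangement in step 3 and supplies the acetal carbon of step 5.

Step 3
Reactants: 3 (2R,3R)-epoxygeranyl 4-methoxybenzyl ether
Product: 4 (2S,3R)-2-ethynyl-1-(4-methoxybenzyloxy)-3,7-dimethyloct-6-en-3-ol
Conditions: LiC≡CH·H2NCH2CH2NH2 (4 equiv), DMSO, rt → 45 °C; then H2O
Reagents that add atoms: lithium acetylide–ethylenediamine complex, [Li+].[C-]#C.NCCN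
Why: SN2 opening of a trisubstituted epoxide by acetylide in a dipolar aprotic solvent, with no Lewis acid to loosen the tertiary C–O bond, should occur at the secondary carbon (C9) with inversion; the trans epoxide thus gives the 8R,9S arrangement with C8 untouched.

Step 4
Reactants: 4 (2S,3R)-2-ethynyl-1-(4-methoxybenzyloxy)-3,7-dimethyloct-6-en-3-ol
Product: 6 (1E,3S,4R)-1-iodo-3-[(4-methoxybenzyloxy)methyl]-2,4,8-trimethylnona-1,7-dien-4-ol, via alkenylalane 5 (not isolated)
Conditions: Me3Al (4 equiv), Cp2ZrCl2 (0.5 equiv), CH2Cl2, 0 °C → rt; then I-I in THF, −30 → 0 °C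
Reagents that add atoms: trimethylaluminium, C[Al](C)C; iodine, I-I
Why: Negishi zirconium-catalysed carboalumination: after the hydroxyl is capped as its aluminium alkoxide, CH3–Al adds syn across the terminal alkyne with methyl at the internal carbon (C10), and iodinolysis with retention gives the E iodoalkene; the mixture is kept at or below room temperature to avoid the chelation-driven geometric isomerisation known for homopropargylic alkoxides.

Step 5
Reactants: 6 (1E,3S,4R)-1-iodo-3-[(4-methoxybenzyloxy)methyl]-2,4,8-trimethylnona-1,7-dien-4-ol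
Product: 7 (2S,4R,5S)-5-[(1E)-1-iodoprop-1-en-2-yl]-2-(4-methoxyphenyl)-4-methyl-4-(4-methylpent-3-en-1-yl)-1,3-dioxane
Conditions: DDQ (1.2 equiv), 4 Å MS, CH2Cl2, 0 °C
Reagents that add atoms: none
Why: Anhydrous DDQ oxidation of the 4-methoxybenzyl ether to the benzylic oxocarbenium ion, which the 1,3-related tertiary hydroxyl traps (oxidative acetalisation); the acetal carbon is expected with aryl equatorial and is removed later.

Step 6
Reactants: 7 (2S,4R,5S)-5-[(1E)-1-iodoprop-1-en-2-yl]-2-(4-methoxyphenyl)-4-methyl-4-(4-methylpent-3-en-1-yl)-1,3-dioxane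
Product: 9 3-[(2S,4R,5S)-5-[(1E)-1-iodoprop-1-en-2-yl]-2-(4-methoxyphenyl)-4-methyl-1,3-dioxan-4-yl]propanal, via diol 8 (not isolated)
Conditions: OsO4 (2 mol%), NaIO4 (4 equiv), 2,6-lutidine, dioxane/H2O 3:1, rt
Reagents that add atoms: osmium tetroxide (catalytic oxygen carrier), O=[Os](=O)(=O)=O; sodium periodate (terminal oxidant), [Na+].[O-]I(=O)(=O)=O
Why: Lemieux–Johnson cleavage: OsO4 should dihydroxylate the electron-rich prenyl alkene far faster than the iodine-deactivated alkene, and periodate cleaves the diol to the C5 aldehyde and acetone; lutidine guards the acetal against acid.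

Step 7
Reactants: 10 2-(trimethylsilyl)ethanol
Product: 11 2-(trimethylsilyl)ethyl 2-bromopropanoate (racemic)
Conditions: CH3CHBrCOBr, pyridine, CH2Cl2, 0 °C
Reagents that add atoms: 2-bromopropanoyl bromide, CC(Br)C(Br)=O
Why: Acylation of a primary alcohol by an acid bromide.

Step 8
Reactants: 11 2-(trimethylsilyl)ethyl 2-bromopropanoate
Product: 13 2-(trimethylsilyl)ethyl 2-(triphenylphosphoranylidene)propanoate, via phosphonium bromide 12 (not isolated)
Conditions: PPh3, toluene, 80 °C; then aq. NaOH (1 M), CH2Cl2, 0 °C
Reagents that add atoms: triphenylphosphine, c1ccc(cc1)P(c1ccccc1)c1ccccc1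
Why: SN2 quaternisation of the phosphine by the α-bromo ester and deprotonation of the salt give the ester-stabilised ylide, the usual preparation of 2-(triphenylphosphoranylidene)propanoates.

Step 9
Reactants: 9 3-[(2S,4R,5S)-5-[(1E)-1-iodoprop-1-en-2-yl]-2-(4-methoxyphenyl)-4-methyl-1,3-dioxan-4-yl]propanal; 13 2-(trimethylsilyl)ethyl 2-(triphenylphosphoranylidene)propanoate
Product: 15 2-(trimethylsilyl)ethyl (2E,4S)-5-[(2S,4R,5S)-5-[(1E)-1-iodoprop-1-en-2-yl]-2-(4-methoxyphenyl)-4-methyl-1,3-dioxan-4-yl]-2-methyl-4-(phenylaminooxy)pent-2-enoate, via aminoxy aldehyde 14 (not isolated)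
Conditions: D-proline (30 mol%), PhNO (1.0 equiv), DMSO, 5 °C; then 13 (1.5 equiv), CH2Cl2, 0 °C → rt
Reagents that add atoms: nitrosobenzene, O=Nc1ccccc1
Why: Proline-catalysed α-aminoxylation (enamine attack on the nitroso oxygen, steered by the carboxylic acid) sets C6 under catalyst control, D-proline giving the S centre; in-situ Wittig olefination with the α-methyl stabilised ylide traps the labile aldehyde as the E-2-methyl enoate before it can racemise.

Step 10
Reactants: 15 the (2E,4S)-4-(phenylaminooxy) enoate
Product: 16 2-(trimethylsilyl)ethyl (2E,4S)-4-hydroxy-5-[(2S,4R,5S)-5-[(1E)-1-iodoprop-1-en-2-yl]-2-(4-methoxyphenyl)-4-methyl-1,3-dioxan-4-yl]-2-methylpent-2-enoate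
Conditions: Cu(OAc)2·H2O (30 mol%), EtOH, rt
Reagents that add atoms: none
Why: Copper-catalysed cleavage of the O–N bond of the anilinoxy ether should free the allylic alcohol without touching the enoate, the iodoalkene or C6; the E geometry keeps the γ-hydroxy ester from lactonising.

Step 11
Reactants: 16 the (2E,4S)-4-hydroxy enoate
Product: 17 2-(trimethylsilyl)ethyl (2E,4S)-4-(tert-butyldimethylsilyloxy)-5-[(2S,4R,5S)-5-[(1E)-1-iodoprop-1-en-2-yl]-2-(4-methoxyphenyl)-4-methyl-1,3-dioxan-4-yl]-2-methylpent-2-enoate
Conditions: TBSCl, imidazole, DMF, rt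
Reagents that add atoms: tert-butyldimethylsilyl chloride, CC(C)(C)[Si](C)(C)Cl
Why: Imidazole-promoted silylation of a secondary alcohol; the bulky silyl ether later serves as the equatorial anchor at C6.

Step 12
Reactants: 17 the silyl-protected iodoalkene enoate
Product: 18 2-(trimethylsilyl)ethyl (2E,4S)-4-(tert-butyldimethylsilyloxy)-5-[(2S,4R,5S)-2-(4-methoxyphenyl)-4-methyl-5-[(2E)-penta-2,4-dien-2-yl]-1,3-dioxan-4-yl]-2-methylpent-2-enoate
Conditions: CH2=CHSnBu3, Pd2(dba)3 (2.5 mol%), AsPh3 (20 mol%), CuI (10 mol%), NMP, rt → 40 °C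
Reagents that add atoms: tributyl(vinyl)stannane, C=C[Sn](CCCC)(CCCC)CCCC
Why: Stille coupling with retention of the iodoalkene geometry gives the E diene under neutral conditions; the diene is made last because it would not survive the osmylation of step 6 or nitrosobenzene in step 9.

Step 13
Reactants: 18 the (E,E)-trienoate
Product: 19 trans-octalin: 2-(trimethylsilyl)ethyl ester with C1=C2, 4α-ester/4β-CH3, 5α-H, 6α-OTBS, 8β-CH3, 9α-H, 10β-CH3 and the 8α-O/11-O 4-methoxybenzylidene acetal (4R,5R,6S,8R,9S,10S)
Conditions: Me2AlCl (2.0 equiv), CH2Cl2, −78 → 0 °C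
Reagents that add atoms: none
Why: Me2AlCl binds the ester carbonyl and lowers the LUMO of the C4=C5 enoate, which adds to the C10=C1–C2=C3 diene in a concerted, asynchronous [4+2] cycloaddition; the closest known reaction type is the Lewis-acid-promoted intramolecular Diels–Alder reaction of (E,E)-undeca-2,8,10-trienoates to trans-octalins. Ring A closes as the new cyclohexene of the cycloaddition, and ring B closes at the same time through the four-atom C6–C9 tether, in a fused mode with a chair-like tether. C5 and C10: the aluminium-bound ester lies endo under the diene, which puts the tether exo and gives the trans fusion, the inside methyl of the E diene becoming the axial angular methyl. C4: the E geometry of the dienophile is transferred suprafacially, so the methyl ends cis to C6 (β, axial) and the ester cis to H5 (α, equatorial). The absolute sense of the three new centres depends on the diene face, and the tether fixes it: only the chair with the C6 silyloxy group equatorial lets O8 and C11 sit trans-diequatorial on the forming ring B, as the six-membered acetal requires, since such a ring cannot span trans-diaxial positions. The step thus needs endo over exo selectivity, secured by Lewis-acid coordination to the ester, and a single diene face, secured by the acetal lock and the equatorial preference of the silyl ether.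

Step 14
Reactants: 19 the trans-octalin acetal
Product: 20 decalin diol: 2-(trimethylsilyl)ethyl ester with 4α-ester/4β-CH3, 6α-OTBS, 8α-OH/8β-CH3, 9β-CH2OH, 10β-CH3 (4R,5R,6S,8R,9S,10S)
Conditions: H2 (1 atm), Pd(OH)2/C, EtOAc/EtOH, rt
Reagents that add atoms: none
Why: Heterogeneous hydrogenation should saturate the cis-disubstituted C1=C2 alkene and hydrogenolyse both benzylic C–O bonds of the arylidene acetal in the same flask; no stereocentre is created or touched.

Step 15
Reactants: 20 the decalin diol
Product: 21 8α-hydroxy C11 aldehyde (4R,5R,6S,8R,9R,10S)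
Conditions: Dess–Martin periodinane (1.3 equiv), NaHCO3, CH2Cl2, 0 °C → rt
Reagents that add atoms: none
Why: Dess–Martin oxidation of the primary alcohol; the tertiary 8-hydroxyl cannot be oxidised, and the equatorial C8–O bond lies near the plane of the enol(ate) of the formyl group, so β-elimination is stereoelectronically disfavoured.

Step 16
Reactants: 21 the 8α-hydroxy C11 aldehyde
Product: 22 9β-vinyl decalin with free 8α-OH (4R,5R,6S,8R,9R,10S)
Conditions: Ph3PCH3Br, KN(SiMe3)2, THF, 0 °C → rt
Reagents that add atoms: methyltriphenylphosphonium bromide, C[P+](c1ccccc1)(c1ccccc1)c1ccccc1.[Br-]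
Why: Wittig methylenation of a hindered aldehyde; the ylide is too weak a base to deprotonate the tertiary alcohol enough to start a retro-aldol cleavage, and C9 keeps its more stable equatorial substituent.

Step 17
Reactants: 23 methyl (2R)-oxirane-2-carboxylate
Product: 24 methyl (2R)-2-hydroxyhex-4-ynoate
Conditions: LiC≡CCH3, BF3·OEt2, THF, −78 °C
Reagents that add atoms: 1-propynyllithium, [Li+].[C-]#CC
Why: Yamaguchi-type alkynylation: the alkynyl–boron species formed at −78 °C opens the terminal epoxide at CH2 and should not add to the ester; the future C16 is not involved, so R is kept.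

Step 18
Reactants: 24 methyl (2R)-2-hydroxyhex-4-ynoate
Product: 26 (3R)-3-hydroxyhept-5-yn-2-one, via Weinreb amide 25 (not isolated)
Conditions: MeNH(OMe)·HCl, i-PrMgCl, THF, −20 °C; then MeMgBr, 0 °C; pH 7 buffer
Reagents that add atoms: methylmagnesium bromide, C[Mg]Br; N,O-dimethylhydroxylamine hydrochloride, CNOC.Cl (its atoms remain only in 25)
Why: In-situ Weinreb amide formation and Grignard addition: the chelated tetrahedral intermediate stops at the ketone, and the magnesium alkoxide of the α-hydroxyl shields C16 from enolisation.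

Step 19
Reactants: 26 (3R)-3-hydroxyhept-5-yn-2-one
Product: 28 (5R)-5-(but-2-yn-1-yl)-4-methylfuran-2(5H)-one, via ester ylide 27 (not isolated)
Conditions: Ph3P=C=C=O, toluene, 90 °C
Reagents that add atoms: (triphenylphosphoranylidene)ketene, O=C=C=P(c1ccccc1)(c1ccccc1)c1ccccc1
Why: Bestmann butenolide synthesis: the hydroxyl adds to the ketenylidene phosphorane and the resulting ester ylide closes by intramolecular Wittig reaction on the methyl ketone; the neutral conditions leave the γ-centre alone.

Step 20
Reactants: 28 (5R)-5-(but-2-yn-1-yl)-4-methylfuran-2(5H)-one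
Product: 30 (5R)-5-[(2E)-3-iodobut-2-en-1-yl]-4-methylfuran-2(5H)-one, via alkenylzirconocene 29 (not isolated)
Conditions: Cp2Zr(H)Cl (1.5 equiv), THF, rt; then I-I, 0 °C
Reagents that add atoms: iodine, I-I
Why: Hydrozirconation–iodination: Zr–H adds syn to the 2-alkyne, zirconium settles on the less hindered methyl-bearing carbon after equilibration with a small excess of reagent, and iodinolysis with retention gives the E 2-iodo-2-alkene; the alkyne should react much faster than the hindered lactone.

Step 21
Reactants: 22 the 9β-vinyl decalin; 30 (5R)-5-[(2E)-3-iodobut-2-en-1-yl]-4-methylfuran-2(5H)-one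
Product: 32 protected target: 2-(trimethylsilyl)ethyl ester and 6-O-TBS ether of 33, via alkylborane 31 (not isolated)
Conditions: 9-BBN (2.5 equiv), THF, rt → 50 °C; then 30, Pd(dppf)Cl2 (5 mol%), AsPh3 (10 mol%), K3PO4 (aq.), DMF, rt
Reagents that add atoms: none
Why: Anti-Markovnikov hydroboration of the terminal alkene and B-alkyl Suzuki–Miyaura coupling form C12–C13 with retention of the iodoalkene geometry, giving the E trisubstituted alkene; phosphate at room temperature is chosen to spare the butenolide γ-hydrogen.

Step 22
Reactants: 32 the protected target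
Product: 33 target acid (4R,5R,6S,8R,9R,10S,16R)
Conditions: (Me2N)3S+ Me3SiF2− (5 equiv), DMF, 0 °C → rt; aq. NaH2PO4 (pH 4)
Reagents that add atoms: none
Why: Fluoride-induced desilylation: attack at silicon cleaves the neopentyl ester by β-elimination (ethene, Me3SiF) without any attack at its carbonyl, and the secondary silyl ether falls in the same flask; the ester is expected to go first, and the carboxylate formed cannot lactonise onto the 6-hydroxyl.

## Compound list

1 | geraniol, (2E)-3,7-dimethylocta-2,6-dien-1-ol | CC(C)=CCC/C(C)=C/CO | starting material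
2 | (2R,3R)-2,3-epoxygeraniol | OC[C@H]1O[C@]1(C)CCC=C(C)C | intermediate
3 | (2R,3R)-epoxygeranyl 4-methoxybenzyl ether | COc1ccc(COC[C@H]2O[C@]2(C)CCC=C(C)C)cc1 | intermediate
4 | (2S,3R)-2-ethynyl-1-(4-methoxybenzyloxy)-3,7-dimethyloct-6-en-3-ol | COc1ccc(COC[C@H](C#C)[C@](C)(O)CCC=C(C)C)cc1 | intermediate
5 | (E)-alkenyl(dimethyl)alane of 4, hydroxyl as its dimethylaluminium alkoxide | COc1ccc(COC[C@H](/C(C)=C/[Al](C)C)[C@](C)(O[Al](C)C)CCC=C(C)C)cc1 | intermediate (not isolated)
6 | (1E,3S,4R)-1-iodo-3-[(4-methoxybenzyloxy)methyl]-2,4,8-trimethylnona-1,7-dien-4-ol | COc1ccc(COC[C@H](/C(C)=C/I)[C@](C)(O)CCC=C(C)C)cc1 | intermediate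
7 | (2S,4R,5S)-5-[(1E)-1-iodoprop-1-en-2-yl]-2-(4-methoxyphenyl)-4-methyl-4-(4-methylpent-3-en-1-yl)-1,3-dioxane | I/C=C(\C)[C@H]1CO[C@H](c2ccc(OC)cc2)O[C@]1(C)CCC=C(C)C | intermediate
8 | vicinal diol from the prenyl alkene of 7 (both epimers at the new carbinol) | I/C=C(\C)[C@H]1CO[C@H](c2ccc(OC)cc2)O[C@]1(C)CCC(O)C(C)(C)O | intermediate (not isolated)
9 | 3-[(2S,4R,5S)-5-[(1E)-1-iodoprop-1-en-2-yl]-2-(4-methoxyphenyl)-4-methyl-1,3-dioxan-4-yl]propanal | I/C=C(\C)[C@H]1CO[C@H](c2ccc(OC)cc2)O[C@]1(C)CCC=O | intermediate
10 | 2-(trimethylsilyl)ethanol | C[Si](C)(C)CCO | starting material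
11 | 2-(trimethylsilyl)ethyl 2-bromopropanoate (racemic) | CC(Br)C(=O)OCC[Si](C)(C)C | intermediate
12 | [1-oxo-1-[2-(trimethylsilyl)ethoxy]propan-2-yl]triphenylphosphonium bromide | CC(C(=O)OCC[Si](C)(C)C)[P+](c1ccccc1)(c1ccccc1)c1ccccc1.[Br-] | intermediate (not isolated)
13 | 2-(trimethylsilyl)ethyl 2-(triphenylphosphoranylidene)propanoate | CC(C(=O)OCC[Si](C)(C)C)=P(c1ccccc1)(c1ccccc1)c1ccccc1 | intermediate
14 | (2S)-3-[dioxanyl of 9]-2-(phenylaminooxy)propanal | I/C=C(\C)[C@H]1CO[C@H](c2ccc(OC)cc2)O[C@]1(C)C[C@H](ONc2ccccc2)C=O | intermediate (not isolated)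
15 | 2-(trimethylsilyl)ethyl (2E,4S)-2-methyl-4-(phenylaminooxy)pent-2-enoate bearing the (2S,4R,5S)-iodoalkenyl dioxane at C5 | I/C=C(\C)[C@H]1CO[C@H](c2ccc(OC)cc2)O[C@]1(C)C[C@H](ONc2ccccc2)/C=C(\C)C(=O)OCC[Si](C)(C)C | intermediate
16 | the corresponding (2E,4S)-4-hydroxy enoate | I/C=C(\C)[C@H]1CO[C@H](c2ccc(OC)cc2)O[C@]1(C)C[C@H](O)/C=C(\C)C(=O)OCC[Si](C)(C)C | intermediate
17 | the corresponding (2E,4S)-4-(tert-butyldimethylsilyloxy) enoate | I/C=C(\C)[C@H]1CO[C@H](c2ccc(OC)cc2)O[C@]1(C)C[C@H](O[Si](C)(C)C(C)(C)C)/C=C(\C)C(=O)OCC[Si](C)(C)C | intermediate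
18 | (E,E)-trienoate: 2-(trimethylsilyl)ethyl (2E,4S)-4-(tert-butyldimethylsilyloxy)-5-[(2S,4R,5S)-2-(4-methoxyphenyl)-4-methyl-5-[(2E)-penta-2,4-dien-2-yl]-1,3-dioxan-4-yl]-2-methylpent-2-enoate | C=C/C=C(\C)[C@H]1CO[C@H](c2ccc(OC)cc2)O[C@]1(C)C[C@H](O[Si](C)(C)C(C)(C)C)/C=C(\C)C(=O)OCC[Si](C)(C)C | intermediate
19 | trans-octalin (labdane numbering): C1=C2; 4α-CO2CH2CH2SiMe3, 4β-CH3; 5α-H; 6α-OTBS; 8β-CH3; 9α-H; 10β-CH3; 8α-O and 11-O joined as the (S)-4-methoxybenzylidene acetal; 4R,5R,6S,8R,9S,10S | COc1ccc(cc1)[C@H]1OC[C@@H]2[C@@]3(C)C=CC[C@@](C)(C(=O)OCC[Si](C)(C)C)[C@@H]3[C@@H](O[Si](C)(C)C(C)(C)C)C[C@@]2(C)O1 | intermediate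
20 | trans-decalin diol: 4α-CO2CH2CH2SiMe3, 4β-CH3; 5α-H; 6α-OTBS; 8α-OH, 8β-CH3; 9β-CH2OH; 10β-CH3; 4R,5R,6S,8R,9S,10S | OC[C@@H]1[C@@]2(C)CCC[C@@](C)(C(=O)OCC[Si](C)(C)C)[C@@H]2[C@@H](O[Si](C)(C)C(C)(C)C)C[C@@]1(C)O | intermediate
21 | as 20 with 9β-CHO | O=C[C@@H]1[C@@]2(C)CCC[C@@](C)(C(=O)OCC[Si](C)(C)C)[C@@H]2[C@@H](O[Si](C)(C)C(C)(C)C)C[C@@]1(C)O | intermediate
22 | as 20 with 9β-CH=CH2 (9R) | C=C[C@@H]1[C@@]2(C)CCC[C@@](C)(C(=O)OCC[Si](C)(C)C)[C@@H]2[C@@H](O[Si](C)(C)C(C)(C)C)C[C@@]1(C)O | intermediate
23 | methyl (2R)-oxirane-2-carboxylate (methyl (R)-glycidate) | COC(=O)[C@H]1CO1 | starting material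
24 | methyl (2R)-2-hydroxyhex-4-ynoate | CC#CC[C@@H](O)C(=O)OC | intermediate
25 | (2R)-2-hydroxy-N-methoxy-N-methylhex-4-ynamide | CC#CC[C@@H](O)C(=O)N(C)OC | intermediate (not isolated)
26 | (3R)-3-hydroxyhept-5-yn-2-one | CC#CC[C@@H](O)C(C)=O | intermediate
27 | (3R)-2-oxohept-5-yn-3-yl (triphenylphosphoranylidene)acetate | CC#CC[C@@H](OC(=O)C=P(c1ccccc1)(c1ccccc1)c1ccccc1)C(C)=O | intermediate (not isolated)
28 | (5R)-5-(but-2-yn-1-yl)-4-methylfuran-2(5H)-one | CC#CC[C@H]1OC(=O)C=C1C | intermediate
29 | chlorobis(cyclopentadienyl)[(2E)-4-[(2R)-3-methyl-5-oxo-2,5-dihydrofuran-2-yl]but-2-en-2-yl]zirconium | C/C(=C\C[C@H]1OC(=O)C=C1C)[Zr](Cl)(C1C=CC=C1)C1C=CC=C1 | intermediate (not isolated)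
30 | (5R)-5-[(2E)-3-iodobut-2-en-1-yl]-4-methylfuran-2(5H)-one | C/C(I)=C\C[C@H]1OC(=O)C=C1C | intermediate
31 | B-alkyl-9-borabicyclo[3.3.1]nonane from 22 (boron on C12) | C1CCC2CCCC1B2CC[C@@H]1[C@@]2(C)CCC[C@@](C)(C(=O)OCC[Si](C)(C)C)[C@@H]2[C@@H](O[Si](C)(C)C(C)(C)C)C[C@@]1(C)O | intermediate (not isolated)
32 | 2-(trimethylsilyl)ethyl ester and 6-O-tert-butyldimethylsilyl ether of 33 | CC1=CC(=O)O[C@@H]1C/C=C(\C)CC[C@@H]1[C@@]2(C)CCC[C@@](C)(C(=O)OCC[Si](C)(C)C)[C@@H]2[C@@H](O[Si](C)(C)C(C)(C)C)C[C@@]1(C)O | intermediate
33 | target: 4α-carboxy-4β,8β,10β-trimethyl trans-decalin with 6α-OH, 8α-OH and a 9β-[(3E)-3-methyl-5-[(2R)-3-methyl-5-oxo-2,5-dihydrofuran-2-yl]pent-3-en-1-yl] chain; 4R,5R,6S,8R,9R,10S,16R | CC1=CC(=O)O[C@@H]1C/C=C(\C)CC[C@@H]1[C@@]2(C)CCC[C@@](C)(C(=O)O)[C@@H]2[C@@H](O)C[C@@]1(C)O | target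

## Step count and least certain steps

Total: 22 steps. Longest linear sequence: 16 steps from geraniol (steps 1–6, 9–16, 21, 22). The ylide branch takes 2 steps (7, 8) and the butenolide branch 4 steps (17–20).

Step 13 (key step). The diene carries its C10 methyl in the inside position, so reaching the s-cis conformation is costly and the cyclisation may be slow. While it is slow, the Lewis acid may ionise the electron-rich arylidene acetal or the silylethyl ester, and warming would erode endo selectivity. Fallback, from 18 back to 19: reduce the ester of 18 with DIBAL-H at −78 °C to allylic alcohol F1 and oxidise with MnO2 to the (E)-2-methyl trienal F2. Cyclise this smaller and more electrophilic dienophile (Me2AlCl at −78 °C, or on gentle warming without Lewis acid) to octalin aldehyde F3. Pinnick oxidation (NaClO2, NaH2PO4, 2-methylbut-2-ene) gives acid F4, and Mitsunobu esterification with 10 (PPh3, DIAD) returns 19.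

Step 3. Backside attack at C9 is hindered (next to the fully substituted C8 and to CH2O), so substitution may be slow and base-induced isomerisation of the epoxide to an allylic alcohol may compete. Fallback, from 3 back to 4: CuI-catalysed addition of CH2=CHMgBr (THF, −30 °C), a cuprate SN2 reaction that is reliable at the secondary carbon of such glycidyl ethers, gives vinyl carbinol F5. TESOTf/2,6-lutidine gives silyl ether F6, and Tsuji–Wacker oxidation (PdCl2, CuCl, O2, DMF/H2O) of the terminal alkene gives methyl ketone F7. KN(SiMe3)2/PhNTf2 at −78 °C gives the terminal enol triflate F8, LDA-induced elimination gives the silyl-protected alkyne F9, and Bu4NF returns 4.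

Step 9. The aminoxy aldehyde may oligomerise or racemise before it is olefinated, a second aminoxylation may occur, and the ylide may be consumed by residual nitrosobenzene. Fallback, from 9 back to 16: copper-catalysed α-oxyamination with TEMPO and a chiral imidazolidinone salt (CuCl2·2H2O cat., air, acetone, −10 °C; the catalyst enantiomer that gives the S centre) gives the isolable TEMPO adduct F10. Wittig reaction with 13 gives enoate F11, and Zn/AcOH cleaves the O–N bond to return 16.

Step 21. Aqueous base may epimerise C16 by deprotonating the butenolide γ-position, and transmetalation of the bulky borane may be slow enough to let that happen. Fallback, from 22 back to 32: hydrozirconation of the terminal alkene with Cp2Zr(H)Cl (2.2 equiv, one being consumed by the hydroxyl) gives alkylzirconocene F12. Transmetalation with ZnCl2 and coupling with 30 under Pd(PPh3)4 in THF (Negishi conditions, no base) returns 32.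

Step 22. Basic fluoride may epimerise C16. If the silyl ether is cleaved before the ester, the 6-alkoxide may close onto the neighbouring ester as a lactone. Removal of the hindered silyl ether may also be incomplete. Fallback, from 22 to 33: Bu4NF in THF removes both silicon groups while no butenolide is present, giving dihydroxy acid F13. Hydroboration with excess 9-BBN (the carboxyl is only converted into an acyloxyborane) gives borane F14. Suzuki coupling with 30 under the conditions of step 21 and mild acidification then give 33 directly.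

## Further compounds

F1 | step 13 | (2E,4S)-allylic alcohol from reduction of the ester of 18 | C=C/C=C(\C)[C@H]1CO[C@H](c2ccc(OC)cc2)O[C@]1(C)C[C@H](O[Si](C)(C)C(C)(C)C)/C=C(\C)CO
F2 | step 13 | (2E,4S)-2-methyl trienal corresponding to 18 | C=C/C=C(\C)[C@H]1CO[C@H](c2ccc(OC)cc2)O[C@]1(C)C[C@H](O[Si](C)(C)C(C)(C)C)/C=C(\C)C=O
F3 | step 13 | trans-octalin as 19 with 4α-CHO | COc1ccc(cc1)[C@H]1OC[C@@H]2[C@@]3(C)C=CC[C@@](C)(C=O)[C@@H]3[C@@H](O[Si](C)(C)C(C)(C)C)C[C@@]2(C)O1
F4 | step 13 | trans-octalin as 19 with 4α-CO2H | COc1ccc(cc1)[C@H]1OC[C@@H]2[C@@]3(C)C=CC[C@@](C)(C(=O)O)[C@@H]3[C@@H](O[Si](C)(C)C(C)(C)C)C[C@@]2(C)O1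
F5 | step 3 | (2S,3R)-2-ethenyl-1-(4-methoxybenzyloxy)-3,7-dimethyloct-6-en-3-ol | COc1ccc(COC[C@H](C=C)[C@](C)(O)CCC=C(C)C)cc1
F6 | step 3 | triethylsilyl ether of F5 | COc1ccc(COC[C@H](C=C)[C@](C)(O[Si](CC)(CC)CC)CCC=C(C)C)cc1
F7 | step 3 | methyl ketone from Wacker oxidation of F6 | COc1ccc(COC[C@H](C(C)=O)[C@](C)(O[Si](CC)(CC)CC)CCC=C(C)C)cc1
F8 | step 3 | terminal enol triflate of F7 | COc1ccc(COC[C@H](C(=C)OS(=O)(=O)C(F)(F)F)[C@](C)(O[Si](CC)(CC)CC)CCC=C(C)C)cc1
F9 | step 3 | triethylsilyl ether of 4 | COc1ccc(COC[C@H](C#C)[C@](C)(O[Si](CC)(CC)CC)CCC=C(C)C)cc1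
F10 | step 9 | (2S)-2-(2,2,6,6-tetramethylpiperidin-1-yloxy) aldehyde from 9 | I/C=C(\C)[C@H]1CO[C@H](c2ccc(OC)cc2)O[C@]1(C)C[C@H](ON2C(C)(C)CCCC2(C)C)C=O
F11 | step 9 | (2E,4S)-4-(2,2,6,6-tetramethylpiperidin-1-yloxy) enoate, silylethyl ester | I/C=C(\C)[C@H]1CO[C@H](c2ccc(OC)cc2)O[C@]1(C)C[C@H](ON2C(C)(C)CCCC2(C)C)/C=C(\C)C(=O)OCC[Si](C)(C)C
F12 | step 21 | alkyl(chloro)zirconocene from 22 (zirconium on C12) | Cl[Zr](CC[C@@H]1[C@@]2(C)CCC[C@@](C)(C(=O)OCC[Si](C)(C)C)[C@@H]2[C@@H](O[Si](C)(C)C(C)(C)C)C[C@@]1(C)O)(C1C=CC=C1)C1C=CC=C1
F13 | step 22 | 9β-vinyl 6α,8α-dihydroxy acid (22 without silicon groups) | C=C[C@@H]1[C@@]2(C)CCC[C@@](C)(C(=O)O)[C@@H]2[C@@H](O)C[C@@]1(C)O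
F14 | step 22 | B-alkyl-9-borabicyclo[3.3.1]nonane from F13 | C1CCC2CCCC1B2CC[C@@H]1[C@@]2(C)CCC[C@@](C)(C(=O)O)[C@@H]2[C@@H](O)C[C@@]1(C)O
A1 | alternative 1 | bicyclic 18,6-lactone with 9β-but-3-ynyl chain and 8-O-triethylsilyl ether | C#CCC[C@@H]2[C@@]3(C)CCC[C@@](C)(C(=O)O4)[C@@H]3[C@@H]4C[C@@]2(C)O[Si](CC)(CC)CC
A2 | alternative 1 | (R)-2-(2-methyl-1,3-dioxolan-2-yl)oxirane | CC1(OCCO1)[C@H]2CO2
A3 | alternative 1 | E-homoallylic alcohol with masked methyl ketone | CC1(OCCO1)[C@H](O)C/C=C(\C)CC[C@@H]2[C@@]3(C)CCC[C@@](C)(C(=O)O4)[C@@H]3[C@@H]4C[C@@]2(C)O[Si](CC)(CC)CC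
A4 | alternative 2 | C5=C10 octalin with 6β-hydroxyl, C8 dioxolane and 9-(2-benzyloxyethyl) chain | c1ccccc1COCC[C@@H]2C3=C([C@H](O)CC24OCCO4)[C@](C)(C(=O)OC)CCC3
A5 | alternative 2 | β-face cyclopropane across C5–C10 | c1ccccc1COCC[C@@H]2[C@@]35C[C@@]5([C@H](O)CC24OCCO4)[C@](C)(C(=O)OC)CCC3
A6 | alternative 3 | (E)-2-methylpenta-2,4-dienoate of the allylic alcohol bearing the phenylsulfonylmethyl alkene | C=C/C=C(\C)C(=O)O[C@@H](CCO[Si](C)(C)C(C)(C)C)/C=C(\C)CS(=O)(=O)c1ccccc1
A7 | alternative 3 | ring A cyclohexene fused to the C4–C6 γ-lactone | O=S(=O)(C[C@@]1(C)CC=C[C@@]2(C)C(=O)O[C@@H](CCO[Si](C)(C)C(C)(C)C)[C@H]12)c1ccccc1
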